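**Plan**
Retrosynthesis: the ring-B acetates and the aldehyde oxidation level of the side chain are adjusted last. The side-chain olefin is then cut (cross-metathesis of an 8-allyl group with methacrolein), followed by C4–C4a (intramolecular Friedel–Crafts acylation), O1–C2 (Mitsunobu etherification), the C8–allyl bond (ortho-lithiation/allylation) and the C–C bond of a β-keto ester.
Enabling feature: on ring A, C8 is occupied by the side chain, so C4a is the only open carbon next to O1, and it lies para to the C7 oxygen. An acyl cation tethered from O1 through C2 and C3 can therefore only attack C4a, which is doubly activated.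
Forward: the ring-A phenol and the ring-B β-hydroxy ester are made separately (3 steps each) and joined at O1–C2. Ring C is then closed at C4–C4a, and the C8 chain is completed on the flavanone.
Stereochemistry: C2 comes from a Noyori transfer hydrogenation that gives the (R)-carbinol; one Mitsunobu inversion makes it (S), and it is not touched again. The (E)-olefin comes from the cross-metathesis with methacrolein.

Key step: step 9

Remark: flavanone numbering is used (O1, C2, C3, C4, C4a, C5–C8, C8a); in step 13 the acetyl groups are taken to leave by hydrolysis, as acetic acid.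

**Step 1**
Reactants: 1 3-(benzyloxy)phenol
Product: 2 1-(benzyloxy)-3-(methoxymethoxy)benzene
Conditions: MOMCl, i-Pr2NEt, CH2Cl2, 0 °C to rt
Reagents that add atoms: chloromethyl methyl ether, COCCl
Why: Williamson-type O-alkylation of the phenol by the α-chloro ether installs the acetal oxygen that will direct the lithiation in step 2.

**Step 2**
Reactants: 2 1-(benzyloxy)-3-(methoxymethoxy)benzene, 3 allyl bromide
Product: 5 2-allyl-1-(benzyloxy)-3-(methoxymethoxy)benzene, via 2-lithio derivative 4 (not isolated)
Conditions: n-BuLi, THF, 0 °C; then CuBr·SMe2 (10 mol %), allyl bromide, −78 °C to rt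
Reagents that add atoms: allyl bromide 3, C=CCBr; n-butyllithium, [Li]CCCC (its lithium is held only by intermediate 4)
Why: directed ortho-metalation removes the most acidic ring proton, the one flanked by both oxygens and chelated by the MOM group, and copper-catalysed allylation of the aryllithium then places the future C8 substituent.

**Step 3**
Reactants: 5 2-allyl-1-(benzyloxy)-3-(methoxymethoxy)benzene
Product: 6 2-allyl-3-(benzyloxy)phenol
Conditions: HCl (cat.), MeOH, 45 °C
Reagents that add atoms: none
Why: acid-catalysed transacetalisation removes the MOM group as dimethoxymethane under conditions that leave the benzyl ether and the allyl group alone.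

**Step 4**
Reactants: 7 3,4-dihydroxybenzaldehyde
Product: 8 3,4-diacetoxybenzaldehyde
Conditions: Ac2O, pyridine, DMAP (cat.), CH2Cl2, 0 °C to rt
Reagents that add atoms: acetic anhydride, CC(=O)OC(C)=O
Why: nucleophile-catalysed O-acylation of both phenols gives the electron-poor ring B that the key step requires.

**Step 5**
Reactants: 8 3,4-diacetoxybenzaldehyde, 9 tert-butyl diazoacetate
Product: 10 tert-butyl 3-(3,4-diacetoxyphenyl)-3-oxopropanoate
Conditions: SnCl2 (10 mol %), CH2Cl2, rt
Reagents that add atoms: tert-butyl diazoacetate 9, CC(C)(C)OC(=O)C=[N+]=[N-]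
Why: Roskamp reaction, in which Lewis-acid-promoted addition of the diazo ester to the aldehyde is followed by a 1,2-hydride shift with loss of nitrogen, gives the β-keto ester without any base that could attack the aryl acetates.

**Step 6**
Reactants: 10 tert-butyl 3-(3,4-diacetoxyphenyl)-3-oxopropanoate
Product: 11 tert-butyl (3R)-3-(3,4-diacetoxyphenyl)-3-hydroxypropanoate
Conditions: RuCl(p-cymene)[(R,R)-TsDPEN] (1 mol %), HCO2H/Et3N (5:2), CH2Cl2, 30 °C
Reagents that add atoms: none
Why: Noyori asymmetric transfer hydrogenation of an aryl ketone, in which the CH/π contact between the cymene ligand and ring B fixes the hydride face, so the (R,R)-ligand should give the (R)-carbinol.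

**Step 7**
Reactants: 6 2-allyl-3-(benzyloxy)phenol, 11 tert-butyl (3R)-3-(3,4-diacetoxyphenyl)-3-hydroxypropanoate
Product: 12 tert-butyl (3S)-3-[2-allyl-3-(benzyloxy)phenoxy]-3-(3,4-diacetoxyphenyl)propanoate
Conditions: PPh3, DIAD, toluene, 0 °C to rt
Reagents that add atoms: none
Why: Mitsunobu etherification, in which the phenol displaces the oxyphosphonium group by SN2 with inversion and so converts the (R)-carbinol into the (S)-aryl ether, while the acetates on ring B disfavour an ionising pathway that would erode the ee.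

**Step 8**
Reactants: 12 tert-butyl (3S)-3-[2-allyl-3-(benzyloxy)phenoxy]-3-(3,4-diacetoxyphenyl)propanoate
Product: 13 (3S)-3-[2-allyl-3-(benzyloxy)phenoxy]-3-(3,4-diacetoxyphenyl)propanoic acid
Conditions: TFA/CH2Cl2 (1:4), Et3SiH, 0 °C to rt
Reagents that add atoms: none
Why: acid-mediated alkyl–oxygen cleavage of the tert-butyl ester frees the acid without base (so no β-elimination of the aryloxy group), and the silane reduces the tert-butyl cation to isobutane before it can alkylate the electron-rich ring A.

**Step 9**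
Reactants: 13 (3S)-3-[2-allyl-3-(benzyloxy)phenoxy]-3-(3,4-diacetoxyphenyl)propanoic acid
Product: 15 (2S)-8-allyl-7-(benzyloxy)-2-(3,4-diacetoxyphenyl)chroman-4-one, via mixed trifluoroacetic anhydride 14 (not isolated)
Conditions: TFAA, CH2Cl2, 0 °C to rt
Reagents that add atoms: trifluoroacetic anhydride, O=C(OC(=O)C(F)(F)F)C(F)(F)F (its trifluoroacetyl group is carried only by intermediate 14)
Why: Trifluoroacetic anhydride converts the acid into mixed anhydride 14, whose ionisation gives an acylium ion held to ring A through C3, C2 and O1; C4a attacks it and loss of the proton restores the arene. The closest known reaction type is the intramolecular Friedel–Crafts acylation of 3-aryloxypropanoic acids to chroman-4-ones. Ring C closes as a six-membered ring by electrophilic aromatic substitution, formally a 6-exo-dig attack on the acylium carbon, which becomes C4 with its oxygen outside the ring. No stereocentre is made, and C2 from step 7 is retained because none of its bonds is broken and no base is present to expel the aryloxy group. The step needs acylation of ring A and not ring B, and only at C4a: C8 carries the allyl group, C4a is ortho to O1 and para to the benzyloxy oxygen, and the tether reaches no other carbon, while the two acetates leave ring B too electron-poor for the competing five-membered indanone closure. The same acetates destabilise a benzylic cation at C2, which should keep the C2–O1 bond from ionising in the acidic medium.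

**Step 10**
Reactants: 15 (2S)-8-allyl-7-(benzyloxy)-2-(3,4-diacetoxyphenyl)chroman-4-one
Product: 16 (2S)-8-allyl-2-(3,4-diacetoxyphenyl)-7-hydroxychroman-4-one
Conditions: BCl3, C6HMe5, CH2Cl2, −78 to −40 °C; MeOH quench
Reagents that add atoms: none
Why: Lewis-acid-mediated debenzylation with pentamethylbenzene as a non-basic cation scavenger (Friedel–Crafts capture of the benzyl cation) should free the 7-hydroxyl at low temperature without touching the allyl group, the acetates or the C2–O1 bond.

**Step 11**
Reactants: 16 (2S)-8-allyl-2-(3,4-diacetoxyphenyl)-7-hydroxychroman-4-one, 17 methacrolein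
Product: 18 (2E)-4-[(2S)-2-(3,4-diacetoxyphenyl)-7-hydroxy-4-oxochroman-8-yl]-2-methylbut-2-enal
Conditions: methacrolein (10 equiv), second-generation Hoveyda–Grubbs catalyst RuCl2(H2IMes)(=CH-C6H4-2-O-i-Pr) (5 mol %), 1,4-benzoquinone (10 mol %), CH2Cl2, 40 °C
Reagents that add atoms: methacrolein 17, CC(=C)C=O
Why: olefin cross-metathesis of a terminal olefin with an electron-poor 1,1-disubstituted partner is selective for the cross product and should give the (E)-enal, in which the formyl group lies trans to the chain, while benzoquinone suppresses double-bond migration by ruthenium hydrides.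

**Step 12**
Reactants: 18 (2E)-4-[(2S)-2-(3,4-diacetoxyphenyl)-7-hydroxy-4-oxochroman-8-yl]-2-methylbut-2-enal
Product: 19 (2S)-2-(3,4-diacetoxyphenyl)-7-hydroxy-8-[(2E)-4-hydroxy-3-methylbut-2-en-1-yl]chroman-4-one
Conditions: NaBH4, EtOH/CH2Cl2 (3:7), −78 °C; AcOH quench
Reagents that add atoms: none
Why: chemoselective 1,2-reduction of the aldehyde by borohydride at low temperature, since the C4 ketone is deactivated as a vinylogous ester by O1 and the 7-oxygen and the aryl acetates are inert at −78 °C.

**Step 13**
Reactants: 19 (2S)-2-(3,4-diacetoxyphenyl)-7-hydroxy-8-[(2E)-4-hydroxy-3-methylbut-2-en-1-yl]chroman-4-one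
Product: 20 (2S)-2-(3,4-dihydroxyphenyl)-7-hydroxy-8-[(2E)-4-hydroxy-3-methylbut-2-en-1-yl]chroman-4-one
Conditions: NH4OAc, MeOH/H2O (4:1), rt
Reagents that add atoms: none
Why: near-neutral solvolysis of the two aryl acetates by acyl–oxygen cleavage frees the catechol without the phenoxide concentrations that would open ring C by retro-oxa-Michael reaction and racemise C2, and it leaves the allylic alcohol untouched.

**Compound list**
1 | 3-(benzyloxy)phenol | Oc1cccc(OCc2ccccc2)c1 | starting material
2 | 1-(benzyloxy)-3-(methoxymethoxy)benzene | COCOc1cccc(OCc2ccccc2)c1 | intermediate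
3 | allyl bromide | C=CCBr | starting material
4 | [2-(benzyloxy)-6-(methoxymethoxy)phenyl]lithium | [Li]c1c(OCOC)cccc1OCc1ccccc1 | intermediate
5 | 2-allyl-1-(benzyloxy)-3-(methoxymethoxy)benzene | C=CCc1c(OCOC)cccc1OCc1ccccc1 | intermediate
6 | 2-allyl-3-(benzyloxy)phenol | C=CCc1c(O)cccc1OCc1ccccc1 | intermediate
7 | 3,4-dihydroxybenzaldehyde | O=Cc1ccc(O)c(O)c1 | starting material
8 | 3,4-diacetoxybenzaldehyde | CC(=O)Oc1ccc(C=O)cc1OC(C)=O | intermediate
9 | tert-butyl diazoacetate | CC(C)(C)OC(=O)C=[N+]=[N-] | starting material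
10 | tert-butyl 3-(3,4-diacetoxyphenyl)-3-oxopropanoate | CC(C)(C)OC(=O)CC(=O)c1ccc(OC(C)=O)c(OC(C)=O)c1 | intermediate
11 | tert-butyl (3R)-3-(3,4-diacetoxyphenyl)-3-hydroxypropanoate | CC(C)(C)OC(=O)C[C@H](c1ccc(OC(C)=O)c(OC(C)=O)c1)O | intermediate
12 | tert-butyl (3S)-3-[2-allyl-3-(benzyloxy)phenoxy]-3-(3,4-diacetoxyphenyl)propanoate | CC(C)(C)OC(=O)C[C@@H](c1ccc(OC(C)=O)c(OC(C)=O)c1)Oc1cccc(OCc2ccccc2)c1CC=C | intermediate
13 | (3S)-3-[2-allyl-3-(benzyloxy)phenoxy]-3-(3,4-diacetoxyphenyl)propanoic acid | OC(=O)C[C@@H](c1ccc(OC(C)=O)c(OC(C)=O)c1)Oc1cccc(OCc2ccccc2)c1CC=C | intermediate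
14 | (3S)-3-[2-allyl-3-(benzyloxy)phenoxy]-3-(3,4-diacetoxyphenyl)propanoic trifluoroacetic anhydride | O=C(OC(=O)C(F)(F)F)C[C@@H](c1ccc(OC(C)=O)c(OC(C)=O)c1)Oc1cccc(OCc2ccccc2)c1CC=C | intermediate
15 | (2S)-8-allyl-7-(benzyloxy)-2-(3,4-diacetoxyphenyl)chroman-4-one | C=CCc1c(OCc3ccccc3)ccc2c1O[C@H](c1ccc(OC(C)=O)c(OC(C)=O)c1)CC2=O | intermediate
16 | (2S)-8-allyl-2-(3,4-diacetoxyphenyl)-7-hydroxychroman-4-one | C=CCc1c(O)ccc2c1O[C@H](c1ccc(OC(C)=O)c(OC(C)=O)c1)CC2=O | intermediate
17 | methacrolein | CC(=C)C=O | starting material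
18 | (2E)-4-[(2S)-2-(3,4-diacetoxyphenyl)-7-hydroxy-4-oxochroman-8-yl]-2-methylbut-2-enal | C/C(=C\Cc1c(O)ccc2c1O[C@H](c1ccc(OC(C)=O)c(OC(C)=O)c1)CC2=O)C=O | intermediate
19 | (2S)-2-(3,4-diacetoxyphenyl)-7-hydroxy-8-[(2E)-4-hydroxy-3-methylbut-2-en-1-yl]chroman-4-one | C/C(=C\Cc1c(O)ccc2c1O[C@H](c1ccc(OC(C)=O)c(OC(C)=O)c1)CC2=O)CO | intermediate
20 | (2S)-2-(3,4-dihydroxyphenyl)-7-hydroxy-8-[(2E)-4-hydroxy-3-methylbut-2-en-1-yl]chroman-4-one | C/C(=C\Cc1c(O)ccc2c1O[C@H](c1ccc(O)c(O)c1)CC2=O)CO | target

**Step count and risks**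
Total step count: 13. Longest linear sequence: 10 steps (steps 1–3 or 4–6, then 7–13).

Steps most likely to fail:

Step 7. The activated carbinol may eliminate across the acidic α-methylene to the cinnamate instead of being displaced. Partial ionisation at the benzylic carbon would lower the ee, and the phenoxide may also pick up an acetyl group from ring B. The fallback makes the ether at the alcohol oxidation level, where no acidic α-hydrogens exist; it sets out from aldehyde 8 and phenol 6 and returns at acid 13.
- Keck allylation of 8 (allyltributylstannane, Ti(O-i-Pr)4 and the BINOL enantiomer that delivers the (R)-carbinol) should give (1R)-1-(3,4-diacetoxyphenyl)but-3-en-1-ol F1.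
- Ozonolysis with PPh3 work-up and reduction of the hydroxy aldehyde with NaBH(OAc)3 should give (1R)-1-(3,4-diacetoxyphenyl)propane-1,3-diol F2.
- Silylation of the primary hydroxyl (TIPSOTf, 2,6-lutidine, −78 °C) should give (1R)-1-(3,4-diacetoxyphenyl)-3-[(triisopropylsilyl)oxy]propan-1-ol F3.
- Mitsunobu coupling with 6 (PPh3, DIAD) should give, with inversion, [(3S)-3-[2-allyl-3-(benzyloxy)phenoxy]-3-(3,4-diacetoxyphenyl)propoxy]triisopropylsilane F4.
- HF·pyridine should free (3S)-3-[2-allyl-3-(benzyloxy)phenoxy]-3-(3,4-diacetoxyphenyl)propan-1-ol F5.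
- TEMPO with PhI(OAc)2 in aqueous MeCN should oxidise F5 to 13.

Step 9. The acidic medium may heterolyse the C2–O1 bond, losing the phenol or racemising C2. If acylation is slow, trifluoroacetylation of ring A or loss of the benzyl group could compete. Changing to the acid chloride with SnCl4 at −78 °C would be a change of conditions only. The fallback closes ring C from the other side, at O1–C2; it sets out from phenol 6 and aldehyde 8 and returns at 15.
- Fries-type C-acetylation of 6 (Ac2O, BF3·OEt2) should give 1-[3-allyl-4-(benzyloxy)-2-hydroxyphenyl]ethan-1-one F6.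
- BF3·OEt2-mediated Claisen–Schmidt condensation with 8, an acidic medium that spares the acetates, should give 4-[(1E)-3-[3-allyl-4-(benzyloxy)-2-hydroxyphenyl]-3-oxoprop-1-en-1-yl]-1,2-phenylene diacetate F7.
- Intramolecular oxa-Michael addition under a quinine- or quinidine-derived bifunctional thiourea (the pseudoenantiomer that gives the (S)-flavanone) should close ring C to 15.
- The configuration at C2 would then rest on catalyst control and would need upgrading by crystallisation or chiral chromatography.

Step 11. Ruthenium hydrides may move the allyl double bond into conjugation with ring A. Turnover with the electron-poor 1,1-disubstituted partner may be slow, and the free ortho-phenol may bind the catalyst. The fallback builds the olefin by carbonyl olefination; it sets out from 15 and returns at 18.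
- Lemieux–Johnson cleavage of the allyl group (OsO4 cat., NaIO4, 2,6-lutidine, dioxane/H2O) should give 2-[(2S)-7-(benzyloxy)-2-(3,4-diacetoxyphenyl)-4-oxochroman-8-yl]acetaldehyde F8.
- Wittig reaction with the stabilised ylide 2-(triphenylphosphoranylidene)propanal (toluene, 60 °C) should give (2E)-4-[(2S)-7-(benzyloxy)-2-(3,4-diacetoxyphenyl)-4-oxochroman-8-yl]-2-methylbut-2-enal F9.
- Debenzylation as in step 10 (BCl3, C6HMe5, −78 °C) should then give 18.

**Further compounds**
F1 | step 7 | (1R)-1-(3,4-diacetoxyphenyl)but-3-en-1-ol | C=CC[C@H](c1ccc(OC(C)=O)c(OC(C)=O)c1)O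
F2 | step 7 | (1R)-1-(3,4-diacetoxyphenyl)propane-1,3-diol | OCC[C@H](c1ccc(OC(C)=O)c(OC(C)=O)c1)O
F3 | step 7 | (1R)-1-(3,4-diacetoxyphenyl)-3-[(triisopropylsilyl)oxy]propan-1-ol | CC(C)[Si](OCC[C@H](c1ccc(OC(C)=O)c(OC(C)=O)c1)O)(C(C)C)C(C)C
F4 | step 7 | [(3S)-3-[2-allyl-3-(benzyloxy)phenoxy]-3-(3,4-diacetoxyphenyl)propoxy]triisopropylsilane | CC(C)[Si](OCC[C@@H](c1ccc(OC(C)=O)c(OC(C)=O)c1)Oc1cccc(OCc2ccccc2)c1CC=C)(C(C)C)C(C)C
F5 | step 7 | (3S)-3-[2-allyl-3-(benzyloxy)phenoxy]-3-(3,4-diacetoxyphenyl)propan-1-ol | OCC[C@@H](c1ccc(OC(C)=O)c(OC(C)=O)c1)Oc1cccc(OCc2ccccc2)c1CC=C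
F6 | step 9 | 1-[3-allyl-4-(benzyloxy)-2-hydroxyphenyl]ethan-1-one | CC(=O)c1ccc(OCc2ccccc2)c(CC=C)c1O
F7 | step 9 | 4-[(1E)-3-[3-allyl-4-(benzyloxy)-2-hydroxyphenyl]-3-oxoprop-1-en-1-yl]-1,2-phenylene diacetate | CC(=O)Oc1ccc(/C=C/C(=O)c2ccc(OCc3ccccc3)c(CC=C)c2O)cc1OC(C)=O
F8 | step 11 | 2-[(2S)-7-(benzyloxy)-2-(3,4-diacetoxyphenyl)-4-oxochroman-8-yl]acetaldehyde | O=CCc1c(OCc3ccccc3)ccc2c1O[C@H](c1ccc(OC(C)=O)c(OC(C)=O)c1)CC2=O
F9 | step 11 | (2E)-4-[(2S)-7-(benzyloxy)-2-(3,4-diacetoxyphenyl)-4-oxochroman-8-yl]-2-methylbut-2-enal | C/C(=C\Cc1c(OCc3ccccc3)ccc2c1O[C@H](c1ccc(OC(C)=O)c(OC(C)=O)c1)CC2=O)C=O
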